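I stop this flask at the peak of intermediate B, so I want that peak's time and height before I commit.

common to all: substrate 0.80 M

| charge | reagent | capture agent | remark | time |
|---|---|---|---|---|
| ash | 0.60 equiv | 0.040 M | the very flask that is asked about, followed so far |  |
| flask | 0.600 equiv | 0.0400 M |  | 2.5 d |

- ash (time / h: intermediate B / %, product / %): 1.33: 8.5, 0.9; 2.00: 13.2, 1.7; 3.00: 17.5, 3.0; 5.00: 19.6, 7.3; 8.00: 16.6, 13.2; 12.0: 13.0, 19.7; 20.0: 7.7, 28.8

(each reading ± 0.3 percentage points)

- when, up to 2.5 d, the flask holds most intermediate B
- the amount of intermediate B, in percent of the substrate charged, at that time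
- the first time at which intermediate B reaches 5.9%, in the same percent

- the earlier runs were read with a standard deviation of 0.3 percentage points

From below, the peak stands at least at the highest reading, 19.6% at 5.00 h, within the scatter. From above, if the curve bends downward there, the chord through the readings at 2.00 h and 3.00 h and the chord through 5.00 h and 8.00 h pass over it, and they cross near 3.77 h, at 20.8%.

To tighten this I use the drain, the fraction of the standing intermediate B that turns up as product per hour, an apparent first-order constant, read between 8.00 h and 12.0 h as 0.110 h⁻¹. At the peak, intermediate B plus product gains at the drain times intermediate B. That sum gains 6.4 points from 3.00 h to 5.00 h, then 2.9 points by 8.00 h. Interpolating between those midpoints, I put the peak at 5.17 h. The height is then a small correction to the reading, about 0.18 points, so my estimate of the top is 19.8%, give or take 0.3 points.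

The forecast says 0.19 d (0.16 d to 0.22 d), 19.9% (19.4% to 20.8%) and 0.95 h (0.8 h to 1.1 h), on the ground that “Product tracks intermediate B cleanly”. Its height lies above my tightened top but below the chords, and its time is earlier than mine.

This flask gives 0.195 d, 19.6% and 1.03 h.

    capture agent + intermediate B → trapped intermediate (k = 0.260 L mol⁻¹ h⁻¹)
    substrate ⇌ intermediate A (K = 2.20, k = 0.630 h⁻¹)
    intermediate B ⇌ intermediate C (K = 2.00, k = 0.180 h⁻¹)
    reagent + intermediate A → intermediate B (k = 0.640 L mol⁻¹ h⁻¹)
    intermediate B → product (k = 0.110 h⁻¹)

At 0.292 d this flask still holds 17.9%. From 1.25 d to 2.5 d, the drain times the logarithmic mean of intermediate B gives 12 points of product, and this flask gains 12 points. A neighbour flask with 0.240 equiv of reagent, its other charges as in this one, peaks at 8.85%, and at that moment the drain has its product gaining at a pace of 8.85% every 9.09 h.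

The runs are simulated from invented constants; the scatter is artificial.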